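The rate constants can stay unknown here: you can reckon both flasks from the dawn run.

| flask | solid substrate | remark | time |
|---|---|---|---|
| dawn | 0.33 M | run made earlier |  |
| south-west | 0.50 M |  | 12 h |
| north-west | 0.30 M |  | 6.0 h |

dawn run (percent of the solid substrate charged)

| time / h | target / % |
|---|---|
| 0.250 | 1 |
| 0.667 | 7 |
| 1.33 | 11 |
| 2.00 | 23 |
| 3.00 | 33 |
| 4.00 | 46 |

(each reading ± 1.5 percentage points)

- percent here means solid substrate units held: one self-condensation product counts as two
- what is said of target includes crystals
- solid substrate, crystals is a solid; its amount is given per volume of the solution
- what may be going on: crystals <-> target; solid substrate <-> starting material; starting material -> target; 2 starting material -> self-condensation product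
- at the start none of the solid substrate is in solution
- what has only dissolved of solid substrate counts as not reacted

- which of the two ends with the higher amount of target, in percent of the solid substrate charged ("neither" if they lie within 2 percentage points) (south-west / north-west / neither)
- target at the end, in percent of the solid substrate charged, south-west
- target at the end, in percent of the solid substrate charged, north-west

Dawn target climbs in a line, from 23% at 2.00 h to 46% at 4.00 h: twice the target in twice the time, though the unreacted part of the dawn charge had shrunk to at most 54.0%. I read this as a zero-order feed with dissolution as the rate-limiting step, and I assume that the absolute gain per hour does not depend on the charge.

So scale the last dawn fraction by the ratio of charges and the ratio of times. South-west gets 91.1%, and that figure is its delivery number, the fraction of its own charge that the dawn gain per hour supplies in its time. North-west gets 75.9%. Both are estimates, the reading 46% multiplied up, so its scatter of 1.5 percentage points is multiplied with it, to about 3 points in south-west and 2.5 points in north-west. Both lie under the whole charge, so I read target straight off them, south-west ahead by 15 points, more than the margin.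

Is one number enough? The slope counts target gained, so a steady loss of starting material eats solid unseen, and the number holds while that lost share stays under 8.92% in south-west and 24.1% in north-west. The dawn line cannot show that share.

The forecast says south-west, with south-west at 80%, below my figure, and north-west at 74%, holding that “Loss exhausts the solid sooner”.

    crystals ⇌ target, rate k1*(cs1 - [target]) while solid is left; crystals form when [target] > cs1 (solubility = 0.260 M, k = 2.30 /min)
    solid substrate ⇌ starting material, rate k2*(cs2 - [starting material]) while solid is left; crystals form when [starting material] > cs2 (solubility = 0.0780 M, k = 0.00840 /min)
    starting material → target, rate k3*[starting material]/(1 + ([starting material]/sat3)) (0.150 M, k = 0.240 /min)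
    2 starting material → self-condensation product (k = 0.150 /M/min)

The flasks give 90.3% of target in south-west and 74.8% in north-west, against delivery numbers of 91.1% and 75.9%. At 12.0 h south-west holds 0.306% as self-condensation product, far below the allowance of 8.92%, and that step makes no difference to its target. Take a further flask like south-west but charged with 2.0 M: its delivery number falls to 22.8%, and at 12.0 h it holds 22.6% of target.

(The earlier runs and the new flask are simulated with constants of no real substance, noise included.)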